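**Strategy.** The bicyclo[3.3.1]nonane core is disconnected at the C4–C5 bond of ring A. C5 is the α-carbon of the C9 bridging ketone in ring B and C4 is an sp2 carbon of the three-carbon bridge, so a silyl enol ether of C9 can attack a gold-activated bromo-ynone that hangs from C1 (6-endo-dig). This single operation turns a monocyclic cyclohexanone into the bridged dione with C2 already oxidised and C4 carrying bromine for exchange to oxygen. The precursor, a 2-alkynoyl-2-prenyl-4-geranylcyclohexanone enol ether, comes from an Enders hydrazone alkylation, a cuprate/aldol sequence and an anti-selective prenylation; bridgehead geranylation and C3 aroylation finish the route.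

Key step: step 10

Remark on the chemistry (assumptions): the core is numbered C1 (prenyl bridgehead), C2–C3–C4 (acyl-dione bridge), C5 (geranyl bridgehead), C6 (CH2), C7 (CH-geranyl), C8 (CMe2), C9 (bridging C=O). Ring A = C1–C2–C3–C4–C5–C9; ring B = C1–C9–C5–C6–C7–C8. Geranyl = (2E)-3,7-dimethylocta-2,6-dienyl; prenyl = 3-methylbut-2-enyl. The tautomers of the 2-aroyl-1,3-dione are treated as one compound. The sense of induction in step 2 is assigned by analogy with the established outcome of SAMP/RAMP alkylations of cyclic ketones.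

**Step 1**
Reactants: 1 1,4-dioxaspiro[4.5]decan-7-one; 2 (R)-1-amino-2-(methoxymethyl)pyrrolidine (RAMP)
Product: 3 RAMP hydrazone of 1,4-dioxaspiro[4.5]decan-7-one
Conditions: neat, 60 °C, 4 Å molecular sieves
Reagents that add atoms: RAMP (2), COC[C@H]1CCCN1N
Why: Condensation of the ketone with the hydrazine auxiliary (hydrazone formation) is driven by loss of water and creates no stereocentre.

**Step 2**
Reactants: 3 RAMP hydrazone of 1,4-dioxaspiro[4.5]decan-7-one; 4 geranyl bromide
Product: 6 RAMP hydrazone of (8R)-8-geranyl-1,4-dioxaspiro[4.5]decan-7-one, via lithium azaenolate 5 (not isolated)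
Conditions: LiN(i-Pr)2, THF, 0 °C; then 4, −100 °C → rt
Reagents that add atoms: geranyl bromide (4), CC(C)=CCC/C(C)=C/CBr
Why: Enders RAMP-hydrazone α-alkylation: LiN(i-Pr)2 should remove the less hindered C8–H remote from the ketal, and the lithium-chelated azaenolate is alkylated by the allylic bromide (SN2) on the face dictated by the methoxymethylpyrrolidine, which should set the new centre as (8R).

**Step 3**
Reactants: 6 RAMP hydrazone of (8R)-8-geranyl-1,4-dioxaspiro[4.5]decan-7-one
Product: 7 (8R)-8-geranyl-1,4-dioxaspiro[4.5]decan-7-one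
Conditions: CuCl2, THF/H2O, rt; aq. NH3 work-up
Reagents that add atoms: water, O
Why: Copper-assisted hydrolytic cleavage of the hydrazone is mild enough to leave the dioxolane, the alkenes and the α-stereocentre untouched.

**Step 4**
Reactants: 7 (8R)-8-geranyl-1,4-dioxaspiro[4.5]decan-7-one
Product: 9 (4R)-4-geranyl-3-methylcyclohex-2-en-1-one, via tertiary alcohol 8 (not isolated)
Conditions: CeCl3, MeLi, THF, −78 °C; then 1 M aq. HCl, THF, rt
Reagents that add atoms: methyllithium, [Li]C
Why: The weakly basic organocerium adds 1,2 to the ketone without enolising the adjacent stereocentre, and aqueous acid then unmasks the ketone and dehydrates the β-hydroxy ketone to the conjugated enone (a Stork–Danheiser-type carbonyl transposition), leaving the geranyl-bearing carbon as the untouched γ-centre.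

**Step 5**
Reactants: 9 (4R)-4-geranyl-3-methylcyclohex-2-en-1-one; 10 3-(trimethylsilyl)prop-2-ynal
Product: 12 (4R)-4-geranyl-2-[1-hydroxy-3-(trimethylsilyl)prop-2-yn-1-yl]-3,3-dimethylcyclohexan-1-one, via lithium enolate 11 (not isolated)
Conditions: Me2CuLi (from MeLi and CuI), Et2O, −20 → 0 °C; then 10, THF, −78 °C; aq. NH4Cl
Reagents that add atoms: methyllithium (delivered as Me2CuLi), [Li]C; 3-(trimethylsilyl)prop-2-ynal (10), O=CC#C[Si](C)(C)C
Why: Gilman cuprate 1,4-addition builds the C8 gem-dimethyl group (no stereocentre) and the regiodefined lithium enolate is trapped by aldol addition to the ynal; the two new centres form as a mixture that is erased in steps 6 and 7.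

**Step 6**
Reactants: 12 (4R)-4-geranyl-2-[1-hydroxy-3-(trimethylsilyl)prop-2-yn-1-yl]-3,3-dimethylcyclohexan-1-one
Product: 13 (4R)-4-geranyl-3,3-dimethyl-2-[3-(trimethylsilyl)prop-2-ynoyl]cyclohexan-1-one
Conditions: Dess–Martin periodinane, NaHCO3, CH2Cl2, rt
Reagents that add atoms: none
Why: Dess–Martin oxidation converts the secondary propargylic alcohol to the ynone under buffered conditions, giving the 1,3-diketone that makes C1 acidic.

**Step 7**
Reactants: 13 (4R)-4-geranyl-3,3-dimethyl-2-[3-(trimethylsilyl)prop-2-ynoyl]cyclohexan-1-one; 14 prenyl bromide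
Product: 16 (2S,4R)-4-geranyl-3,3-dimethyl-2-prenyl-2-[3-(trimethylsilyl)prop-2-ynoyl]cyclohexan-1-one, via sodium enolate 15 (not isolated)
Conditions: NaH, THF, 0 °C; then 14, DMF co-solvent, 0 °C → rt
Reagents that add atoms: prenyl bromide (14), CC(C)=CCBr
Why: C-alkylation of the 1,3-diketone enolate (SN2 on an allylic bromide): the electrophile should enter axially on the half-chair that keeps the C7 geranyl equatorial, anti to the pseudo-axial C8 methyl and therefore trans to geranyl, which sets the quaternary centre with the alkynoyl arm cis to geranyl (substrate control).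

**Step 8**
Reactants: 16 (2S,4R)-4-geranyl-3,3-dimethyl-2-prenyl-2-[3-(trimethylsilyl)prop-2-ynoyl]cyclohexan-1-one
Product: 17 (2S,4R)-2-(3-bromoprop-2-ynoyl)-4-geranyl-3,3-dimethyl-2-prenylcyclohexan-1-one
Conditions: NBS, AgNO3 (10 mol %), acetone, rt, dark
Reagents that add atoms: N-bromosuccinimide, O=C1CCC(=O)N1Br
Why: Silver-catalysed desilylative bromination of the alkynylsilane with NBS (through the silver acetylide) is much faster than attack of NBS on the trisubstituted alkenes.

**Step 9**
Reactants: 17 (2S,4R)-2-(3-bromoprop-2-ynoyl)-4-geranyl-3,3-dimethyl-2-prenylcyclohexan-1-one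
Product: 18 (4S,6S)-6-(3-bromoprop-2-ynoyl)-1-(tert-butyldimethylsilyloxy)-4-geranyl-5,5-dimethyl-6-prenylcyclohex-1-ene
Conditions: t-BuMe2SiOTf, i-Pr2NEt, CH2Cl2, −78 → 0 °C
Reagents that add atoms: tert-butyldimethylsilyl triflate, CC(C)(C)[Si](C)(C)OS(=O)(=O)C(F)(F)F
Why: Soft enolisation with a silyl triflate and a hindered amine can only occur toward C5 because C1 is quaternary and the ynone has no α-hydrogen, giving the silyl enol ether regiospecifically.

**Step 10**
Reactants: 18 (4S,6S)-6-(3-bromoprop-2-ynoyl)-1-(tert-butyldimethylsilyloxy)-4-geranyl-5,5-dimethyl-6-prenylcyclohex-1-ene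
Product: 19 (1R,5R,7S)-4-bromo-7-geranyl-8,8-dimethyl-1-prenylbicyclo[3.3.1]non-3-ene-2,9-dione
Conditions: [(2-biphenylyl)(t-Bu)2PAu(NCMe)]SbF6 (5 mol %, cationic monovalent gold), acetone, H2O (1 equiv), rt
Reagents that add atoms: none
Why: The cationic phosphine-gold fragment π-activates the bromoalkyne and the C9 silyl enol ether attacks the bromine-bearing alkyne carbon C4 through C5, anti to gold, giving a vinylgold/silyloxocarbenium species that loses the silyl group to water and is protodeaurated to the β-bromo enone. The closest known reaction type is the gold-catalysed Conia-ene-type carbocyclisation of silyl enol ethers onto alkynes and 1-haloalkynes, which is established for bicyclo[3.3.1]nonenone cores of this family. Ring A (C1–C2–C3–C4–C5–C9) is closed in the 6-endo-dig mode. The new C5 stereocentre is fixed by the tether: the alkynoyl arm sits on one face of ring B at C1 and can reach C5 only on that face, so the C2–C3–C4 bridge necessarily spans C1 and C5 on the same face of ring B. The step needs 6-endo over 5-exo closure, which the polarisation of the alkyne by the C2 carbonyl and by bromine (C4 electrophilic) and the bulky biaryl phosphine should secure, and it needs the enol ether to outcompete the prenyl and geranyl alkenes, which its far higher nucleophilicity should secure. A boat-like transition state that keeps the C7 geranyl pseudo-equatorial is expected, as in other closures to cores with an endo C7 substituent.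

**Step 11**
Reactants: 19 (1R,5R,7S)-4-bromo-7-geranyl-8,8-dimethyl-1-prenylbicyclo[3.3.1]non-3-ene-2,9-dione
Product: 20 (1R,5S,7S)-7-geranyl-4-methoxy-8,8-dimethyl-1-prenylbicyclo[3.3.1]non-3-ene-2,9-dione
Conditions: NaOMe, MeOH, 0 °C → rt
Reagents that add atoms: sodium methoxide, [Na+].[O-]C
Why: Addition–elimination (vinylic substitution) of methoxide at the β-carbon of the β-bromo enone gives the vinylogous ester, while the bridging ketone is shielded by its quaternary and bridgehead neighbours.

**Step 12**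
Reactants: 20 (1R,5S,7S)-7-geranyl-4-methoxy-8,8-dimethyl-1-prenylbicyclo[3.3.1]non-3-ene-2,9-dione; 4 geranyl bromide
Product: 22 (1R,5S,7S)-5,7-digeranyl-4-methoxy-8,8-dimethyl-1-prenylbicyclo[3.3.1]non-3-ene-2,9-dione, via bridgehead C5-lithio species 21 (not isolated)
Conditions: LiN(i-Pr)2, THF, −78 °C; then 4, −78 → 0 °C
Reagents that add atoms: geranyl bromide (4), CC(C)=CCC/C(C)=C/CBr
Why: Bridgehead lithiation–alkylation of a bicyclic vinylogous ester: the C5–H is acidified by the C9 ketone and the adjacent enol ether, the pyramidal bridgehead anion cannot invert, and alkylation with the allylic bromide should occur with retention.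

**Step 13**
Reactants: 23 3,4-dihydroxybenzoic acid
Product: 24 tert-butyldimethylsilyl 3,4-bis(tert-butyldimethylsilyloxy)benzoate
Conditions: t-BuMe2SiCl (3.5 equiv), imidazole, DMF, rt
Reagents that add atoms: tert-butyldimethylsilyl chloride, CC(C)(C)[Si](C)(C)Cl
Why: Silylation of the carboxylic acid and both phenols with the silyl chloride and imidazole protects the catechol against the organolithium of step 15.

**Step 14**
Reactants: 24 tert-butyldimethylsilyl 3,4-bis(tert-butyldimethylsilyloxy)benzoate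
Product: 25 3,4-bis(tert-butyldimethylsilyloxy)benzoyl chloride
Conditions: (COCl)2, DMF (cat.), CH2Cl2, 0 °C → rt
Reagents that add atoms: oxalyl chloride, O=C(Cl)C(=O)Cl
Why: Oxalyl chloride with catalytic DMF converts a silyl ester directly into the acid chloride (Vilsmeier-type activation) under neutral conditions that leave aryl silyl ethers intact.

**Step 15**
Reactants: 22 (1R,5S,7S)-5,7-digeranyl-4-methoxy-8,8-dimethyl-1-prenylbicyclo[3.3.1]non-3-ene-2,9-dione; 25 3,4-bis(tert-butyldimethylsilyloxy)benzoyl chloride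
Product: 27 3-[3,4-bis(tert-butyldimethylsilyloxy)benzoyl]-5,7-digeranyl-4-methoxy-8,8-dimethyl-1-prenylbicyclo[3.3.1]non-3-ene-2,9-dione, via C3-lithio species 26 (not isolated)
Conditions: lithium 2,2,6,6-tetramethylpiperidide, THF, −78 °C; then 25, −78 °C
Reagents that add atoms: 3,4-bis(tert-butyldimethylsilyloxy)benzoyl chloride (25), O=C(Cl)c1ccc(O[Si](C)(C)C(C)(C)C)c(O[Si](C)(C)C(C)(C)C)c1
Why: Vinylic lithiation at C3, the only remaining acidic C–H (α to the C2 carbonyl and β to the methoxy group), followed by C-acylation of the vinyllithium with the aroyl chloride.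

**Step 16**
Reactants: 27 3-[3,4-bis(tert-butyldimethylsilyloxy)benzoyl]-5,7-digeranyl-4-methoxy-8,8-dimethyl-1-prenylbicyclo[3.3.1]non-3-ene-2,9-dione
Product: 28 Oblongifolin D
Conditions: LiOH, 1,4-dioxane/H2O (degassed), 90 °C, argon; then 1 M HCl to pH 3, 0 °C
Reagents that add atoms: lithium hydroxide, [Li+].[OH-]
Why: Hydroxide should cleave the vinylogous methyl ester by addition–elimination at C4 and the aryl silyl ethers by attack at silicon, and cold acidification then gives the enolised 2-aroyl-1,3-dione without touching any stereocentre.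

**Compound list**

1 | 1,4-dioxaspiro[4.5]decan-7-one | O=C1CCCC2(OCCO2)C1 | starting material
2 | (R)-1-amino-2-(methoxymethyl)pyrrolidine (RAMP) | COC[C@H]1CCCN1N | starting material
3 | RAMP hydrazone of 1,4-dioxaspiro[4.5]decan-7-one | COC[C@H]1CCCN1N=C1CCCC2(OCCO2)C1 | intermediate
4 | geranyl bromide, (2E)-1-bromo-3,7-dimethylocta-2,6-diene | CC(C)=CCC/C(C)=C/CBr | starting material
5 | lithium azaenolate of 3, deprotonated at C8 (not isolated) | COC[C@H]1CCCN1N([Li])C1=CCCC2(OCCO2)C1 | intermediate
6 | RAMP hydrazone of (8R)-8-geranyl-1,4-dioxaspiro[4.5]decan-7-one | CC(C)=CCC/C(C)=C/C[C@H]1CCC2(OCCO2)CC1=NN1CCC[C@@H]1COC | intermediate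
7 | (8R)-8-geranyl-1,4-dioxaspiro[4.5]decan-7-one | CC(C)=CCC/C(C)=C/C[C@H]1CCC2(OCCO2)CC1=O | intermediate
8 | (8R)-8-geranyl-7-methyl-1,4-dioxaspiro[4.5]decan-7-ol, both C7 epimers (not isolated) | CC(C)=CCC/C(C)=C/C[C@H]1CCC2(OCCO2)CC1(C)O | intermediate
9 | (4R)-4-geranyl-3-methylcyclohex-2-en-1-one | CC(C)=CCC/C(C)=C/C[C@H]1CCC(=O)C=C1C | intermediate
10 | 3-(trimethylsilyl)prop-2-ynal | O=CC#C[Si](C)(C)C | starting material
11 | lithium (4R)-4-geranyl-3,3-dimethylcyclohex-1-en-1-olate (not isolated) | CC(C)=CCC/C(C)=C/C[C@H]1CCC(O[Li])=CC1(C)C | intermediate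
12 | (4R)-4-geranyl-2-[1-hydroxy-3-(trimethylsilyl)prop-2-yn-1-yl]-3,3-dimethylcyclohexan-1-one, mixture at C2 and the carbinol carbon | CC(C)=CCC/C(C)=C/C[C@H]1CCC(=O)C(C(O)C#C[Si](C)(C)C)C1(C)C | intermediate
13 | (4R)-4-geranyl-3,3-dimethyl-2-[3-(trimethylsilyl)prop-2-ynoyl]cyclohexan-1-one, keto/enol mixture | CC(C)=CCC/C(C)=C/C[C@H]1CCC(=O)C(C(=O)C#C[Si](C)(C)C)C1(C)C | intermediate
14 | prenyl bromide, 1-bromo-3-methylbut-2-ene | CC(C)=CCBr | starting material
15 | sodium enolate of 13 (not isolated) | CC(C)=CCC/C(C)=C/C[C@H]1CCC(=O)C(=C(O[Na])C#C[Si](C)(C)C)C1(C)C | intermediate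
16 | (2S,4R)-4-geranyl-3,3-dimethyl-2-prenyl-2-[3-(trimethylsilyl)prop-2-ynoyl]cyclohexan-1-one, prenyl trans to geranyl | CC(C)=CCC/C(C)=C/C[C@H]1CCC(=O)[C@@](CC=C(C)C)(C(=O)C#C[Si](C)(C)C)C1(C)C | intermediate
17 | (2S,4R)-2-(3-bromoprop-2-ynoyl)-4-geranyl-3,3-dimethyl-2-prenylcyclohexan-1-one | CC(C)=CCC/C(C)=C/C[C@H]1CCC(=O)[C@@](CC=C(C)C)(C(=O)C#CBr)C1(C)C | intermediate
18 | (4S,6S)-6-(3-bromoprop-2-ynoyl)-1-(tert-butyldimethylsilyloxy)-4-geranyl-5,5-dimethyl-6-prenylcyclohex-1-ene | CC(C)=CCC/C(C)=C/C[C@H]1CC=C(O[Si](C)(C)C(C)(C)C)[C@@](CC=C(C)C)(C(=O)C#CBr)C1(C)C | intermediate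
19 | (1R,5R,7S)-4-bromo-7-geranyl-8,8-dimethyl-1-prenylbicyclo[3.3.1]non-3-ene-2,9-dione, geranyl on the face of ring B that carries the C2–C4 bridge | CC(C)=CCC/C(C)=C/C[C@H]1C[C@@H]2C(=O)[C@@](CC=C(C)C)(C(=O)C=C2Br)C1(C)C | intermediate
20 | (1R,5S,7S)-7-geranyl-4-methoxy-8,8-dimethyl-1-prenylbicyclo[3.3.1]non-3-ene-2,9-dione | CC(C)=CCC/C(C)=C/C[C@H]1C[C@@H]2C(=O)[C@@](CC=C(C)C)(C(=O)C=C2OC)C1(C)C | intermediate
21 | bridgehead C5-lithio derivative of 20 (not isolated) | CC(C)=CCC/C(C)=C/C[C@H]1C[C@]2([Li])C(=O)[C@@](CC=C(C)C)(C(=O)C=C2OC)C1(C)C | intermediate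
22 | (1R,5S,7S)-5,7-digeranyl-4-methoxy-8,8-dimethyl-1-prenylbicyclo[3.3.1]non-3-ene-2,9-dione | CC(C)=CCC/C(C)=C/C[C@H]1C[C@]2(C/C=C(\C)CCC=C(C)C)C(=O)[C@@](CC=C(C)C)(C(=O)C=C2OC)C1(C)C | intermediate
23 | 3,4-dihydroxybenzoic acid (protocatechuic acid) | OC(=O)c1ccc(O)c(O)c1 | starting material
24 | tert-butyldimethylsilyl 3,4-bis(tert-butyldimethylsilyloxy)benzoate | CC(C)(C)[Si](C)(C)OC(=O)c1ccc(O[Si](C)(C)C(C)(C)C)c(O[Si](C)(C)C(C)(C)C)c1 | intermediate
25 | 3,4-bis(tert-butyldimethylsilyloxy)benzoyl chloride | O=C(Cl)c1ccc(O[Si](C)(C)C(C)(C)C)c(O[Si](C)(C)C(C)(C)C)c1 | intermediate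
26 | C3-lithio derivative of 22 (not isolated) | CC(C)=CCC/C(C)=C/C[C@H]1C[C@]2(C/C=C(\C)CCC=C(C)C)C(=O)[C@@](CC=C(C)C)(C(=O)C([Li])=C2OC)C1(C)C | intermediate
27 | 3-[3,4-bis(tert-butyldimethylsilyloxy)benzoyl]-5,7-digeranyl-4-methoxy-8,8-dimethyl-1-prenylbicyclo[3.3.1]non-3-ene-2,9-dione, C1/C5/C7 arranged as in 22 | CC(C)=CCC/C(C)=C/C[C@H]1C[C@]2(C/C=C(\C)CCC=C(C)C)C(=O)[C@@](CC=C(C)C)(C(=O)C(C(=O)c3ccc(O[Si](C)(C)C(C)(C)C)c(O[Si](C)(C)C(C)(C)C)c3)=C2OC)C1(C)C | intermediate
28 | Oblongifolin D | CC(C)=CCC/C(C)=C/C[C@H]1C[C@]2(C/C=C(\C)CCC=C(C)C)C(=O)[C@@](CC=C(C)C)(C(=O)C(C(=O)c3ccc(O)c(O)c3)=C2O)C1(C)C | target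

**Totals.** Total step count: 16. Longest linear sequence: 14 steps (steps 1–12, 15 and 16); steps 13 and 14 form the two-step aroyl chloride branch.

**Steps most likely to fail and fallbacks**

1. Step 10 (key ring closure). The electron-poor ynone may be activated only sluggishly by gold, or closure may leak into the 5-exo mode or into an enyne cyclisation through the prenyl alkene. The fallback moves the C2 oxidation behind the ring closure so that the closure runs on an electron-rich propargylic bromoalkyne. It sets out from 17. Luche reduction (NaBH4, CeCl3, MeOH, −78 °C) of the ynone carbonyl would give the propargylic alcohol F1. Treatment with t-BuMe2SiOTf and Et3N would silylate the alcohol and form the enol ether in one operation, giving the bis-silyl compound F2. The same gold catalyst would close ring A to the bicyclic allylic silyl ether F3, and HF·pyridine would release the allylic alcohol F4. Dess–Martin oxidation would then give 19, where the route is rejoined.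

2. Step 12 (bridgehead geranylation). Deprotonation may occur at the vinylic C3–H in competition with the bridgehead C5–H, or the hindered bridgehead anion may alkylate slowly. The fallback uses a temporary blocking group and sets out from 20. Lithium 2,2,6,6-tetramethylpiperidide with Me3SiCl present in situ would block C3 as the C3-silylated vinylogous ester F5. LiN(i-Pr)2 followed by geranyl bromide would then give the bridgehead-geranylated C3-silyl compound F6, and n-Bu4NF would remove the silyl group to return to 22.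

3. Step 7 (quaternisation of C1). O-alkylation of the hindered enolate, attack of the enolate oxygen on the ynone, or erosion of facial selectivity may compete. The fallback replaces the SN2 alkylation by a neutral allylic alkylation under zerovalent palladium catalysis. It sets out from 13: Pd(PPh3)4 with methyl prenyl carbonate in THF at rt would generate a π-prenyl palladium complex that the soft diketone nucleophile attacks at the unsubstituted terminus. This leads directly to 16, with no new compound on the way.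

**Further compounds**

F1 | step 10 | (2R,4R)-2-(3-bromo-1-hydroxyprop-2-yn-1-yl)-4-geranyl-3,3-dimethyl-2-prenylcyclohexan-1-one, both carbinol epimers | CC(C)=CCC/C(C)=C/C[C@H]1CCC(=O)[C@@](CC=C(C)C)(C(O)C#CBr)C1(C)C
F2 | step 10 | silyl ether and silyl enol ether of F1: 6-[3-bromo-1-(tert-butyldimethylsilyloxy)prop-2-yn-1-yl]-1-(tert-butyldimethylsilyloxy)-4-geranyl-5,5-dimethyl-6-prenylcyclohex-1-ene | CC(C)=CCC/C(C)=C/C[C@H]1CC=C(O[Si](C)(C)C(C)(C)C)[C@@](CC=C(C)C)(C(O[Si](C)(C)C(C)(C)C)C#CBr)C1(C)C
F3 | step 10 | 4-bromo-2-(tert-butyldimethylsilyloxy)-7-geranyl-8,8-dimethyl-1-prenylbicyclo[3.3.1]non-3-en-9-one, C1/C5/C7 as in 19 | CC(C)=CCC/C(C)=C/C[C@H]1C[C@@H]2C(=O)[C@@](CC=C(C)C)(C(O[Si](C)(C)C(C)(C)C)C=C2Br)C1(C)C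
F4 | step 10 | 4-bromo-7-geranyl-2-hydroxy-8,8-dimethyl-1-prenylbicyclo[3.3.1]non-3-en-9-one, C1/C5/C7 as in 19 | CC(C)=CCC/C(C)=C/C[C@H]1C[C@@H]2C(=O)[C@@](CC=C(C)C)(C(O)C=C2Br)C1(C)C
F5 | step 12 | 7-geranyl-4-methoxy-8,8-dimethyl-1-prenyl-3-(trimethylsilyl)bicyclo[3.3.1]non-3-ene-2,9-dione, C1/C5/C7 as in 20 | CC(C)=CCC/C(C)=C/C[C@H]1C[C@@H]2C(=O)[C@@](CC=C(C)C)(C(=O)C([Si](C)(C)C)=C2OC)C1(C)C
F6 | step 12 | 5,7-digeranyl-4-methoxy-8,8-dimethyl-1-prenyl-3-(trimethylsilyl)bicyclo[3.3.1]non-3-ene-2,9-dione, C1/C5/C7 as in 22 | CC(C)=CCC/C(C)=C/C[C@H]1C[C@]2(C/C=C(\C)CCC=C(C)C)C(=O)[C@@](CC=C(C)C)(C(=O)C([Si](C)(C)C)=C2OC)C1(C)C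
F0 | step 7 | none | none
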